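A closed flask, a plug-flow tube and two stirred tanks take the same charge, and I have to say which vessel delivers the most target.

| setting | oak | birch | cedar | elm | Saturday's | Tuesday's | Wednesday's | Thursday's |
|---|---|---|---|---|---|---|---|---|
| substrate | 1 M | 0.50 M | 0.75 M | 1 M | 1.0 M | 1.0 M | 1.0 M | 1.0 M |
| reagent | 2 equiv | 2 equiv | 2 equiv | 2 equiv | 2.00 equiv | 2.00 equiv | 2.00 equiv | 2.00 equiv |
| free catalyst | 10 mol% | 10 mol% | 10 mol% | 5 mol% | 10 mol% | 10 mol% | 10 mol% | 10 mol% |
| remark | run made earlier | run made earlier | run made earlier | run made earlier | a closed flask charged with all of it at once and left for 4.0 h | one stirred flow tank at steady state, fed with the mixture as stated, mean residence time 20.0 h | a single well-mixed tank run continuously and read at steady state, 4.0 h in it on average | a tube with plug flow, the mixed feed as stated, residence time 4.0 h |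
| time |  |  |  |  | 4.0 h |  |  | 4.0 h |

| run | time / h | target / % |
|---|---|---|
| oak | 0.500 | 0 |
| oak | 1.33 | 8 |
| oak | 2.50 | 19 |
| oak | 4.00 | 23 |
| birch | 1.33 | 3 |
| birch | 2.50 | 8 |
| birch | 4.00 | 14 |
| birch | 5.00 | 15 |
| cedar | 0.417 | 1 |
| cedar | 0.833 | 6 |
| cedar | 2.00 | 7 |
| cedar | 5.00 | 25 |
| elm | 0.417 | 0 |
| elm | 0.833 | 2 |
| elm | 2.00 | 8 |
| elm | 5.00 | 16 |

(standard deviation of a reading: 1.5 percentage points)

- the stated concentrations are those of everything mixed, before any reaction; amounts are the same in each set-up
- the numbers in the tables scatter by 1.5 percentage points (one standard deviation)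
- the earlier runs were made in a closed, stirred flask
- a reading or a percentage of target counts all its forms, free or not

1. the set-up with the highest amount of target at the outlet or at the end, in percent of the substrate put in ("none" if the first two lie within 2 percentage points) (Saturday's / Tuesday's / Wednesday's / Thursday's / none)
2. amount of target at the outlet or at the end, in percent of the substrate put in, Saturday's
3. amount of target at the outlet or at the end, in percent of the substrate put in, Tuesday's
4. amount of target at the outlet or at the end, in percent of the substrate put in, Wednesday's
5. amount of target at the outlet or at the end, in percent of the substrate put in, Thursday's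

Each set-up has oak's charge, so I take oak as my reference. I reckon with one step, rate = k[substrate] at a fixed charge, and read reacted substrate as target. Integrating it gives the fraction of target as 1 − exp(−kt). Oak's last reading, 23% at 4.00 h, then gives 0.0653 h⁻¹. This is my working constant k, the share of the remaining substrate that becomes target per hour at this charge, a pseudo-first-order constant. It is a reading and carries the scatter.

The first setting is the vessel, at 4.0 h, where kτ is 0.261. Closed flask and tube give the same time to each portion of liquid, so by hand both give 23.0%. A tank works at outlet concentration, and its balance gives kτ/(1 + kτ), so Wednesday's comes to 20.7%, less than the closed flask.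

The second setting is residence time. At 20.0 h, kτ is 1.31, and the same balance gives Tuesday's 56.7%, the highest of my figures.

The forecast also names Tuesday's, with 31% there, 18% for Wednesday's, and 24% and 24% for Saturday's and Thursday's. Of the slowing it says “I read this as catalyst dying”. My figure for Tuesday's is higher than the forecast's.

The flask gives 24.4% for Saturday's, 24.4% for Thursday's, 21.0% for Wednesday's and 53.6% for Tuesday's, the highest.

    catalyst intermediate B → by-product + catalyst intermediate C (k = 11.3 h⁻¹)
    catalyst intermediate C → free catalyst + target (k = 6.54 h⁻¹)
    target + free catalyst ⇌ isomer of the product + free catalyst, rate k3*[free catalyst]*[target] forward; the back reaction follows from the equilibrium constant (K = 0.120, k = 0.891 L mol⁻¹ h⁻¹)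
    substrate + free catalyst ⇌ catalyst intermediate A (K = 1.73 L mol⁻¹, k = 1.34 L mol⁻¹ h⁻¹)
    reagent + catalyst intermediate A → catalyst intermediate B (k = 3.16 L mol⁻¹ h⁻¹)
    substrate + target ⇌ idle adduct, settled at all times (K = 0.730 L mol⁻¹)

Read back through the tank balance, Tuesday's gives k = 0.0578 h⁻¹ and Wednesday's 0.0665 h⁻¹, against 0.0653 h⁻¹ from oak. With Saturday's charge, substrate has a half-life of 5.2 h by its forward step into catalyst intermediate A, way back not counted and other concentrations held at their charge, far longer than the half-lives of 0.11 h, 0.061 h and 0.11 h of catalyst intermediates A, B and C by the steps that carry them on. At the outlet of Wednesday's tank, catalyst intermediate B stands at 0.509% of the substrate charged.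

All runs come from a simulation on assumed constants; scatter was added.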